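The earlier runs and the new flask are calculated on assumed constants; the scatter is artificial.

| setting | north-east | south-east | flask |
|---|---|---|---|
| electrophile | 0.034 M | 0.075 M | 0.050 M |
| nucleophile | 0.15 M | 0.15 M | 0.150 M |
| free base | 0.025 M | 0.025 M | 0.0250 M |
| protic impurity | 1 mM | 1 mM | 1.00 mM |
| remark | run made earlier | run made earlier |  |
| time |  |  | 10 d |

| run | time / d | electrophile / % | product / % |
|---|---|---|---|
| north-east | 0.417 | 77.9 | 19.4 |
| north-east | 1.25 | 61.3 | 36.1 |
| north-east | 2.00 | 53.9 | 42.8 |
| north-east | 3.00 | 48.2 | 48.9 |
| north-east | 5.00 | 41.6 | 55.7 |
| north-east | 6.00 | 39.2 | 57.5 |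
| south-east | 1.04 | 67.4 | 31.7 |
| south-east | 2.08 | 58.2 | 40.2 |
| south-east | 3.00 | 54.3 | 43.9 |
| south-east | 4.00 | 51.1 | 47.3 |
| south-east | 5.00 | 49.1 | 49.1 |
| south-east | 6.00 | 47.9 | 50.8 |

(scatter of a reading: 0.3 percentage points)

- what was read earlier has a scatter of 0.3 percentage points, one standard deviation
- candidate steps: electrophile + nucleophile -> acid set free + product; nucleophile + acid set free <-> protonated nucleophile; acid set free + free base <-> salt of the base; electrophile + protic impurity -> quenched substrate; 2 nucleophile -> homo dimer
- the earlier runs do not show how much of nucleophile is bound; that part of a forecast is a guess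

- part of the electrophile that has reacted at 10 d
- share of the unused nucleophile that is free and not bound as protonated nucleophile, at 10 d

Late on, the south-east run lost its electrophile more slowly than the north-east run, at 0.0247 d⁻¹ against 0.0594 d⁻¹ between their last two readings, though both were charged with the same nucleophile and free base. Electrophile is used by free nucleophile, so this logarithmic fall, a pseudo-first-order rate, reads [nucleophile], and the south-east run held less of it. Each product frees one acid set free, which free base and nucleophile can both bind, so we carry the base cover, the share of the charged electrophile whose acid the charged free base can hold: 50.0% in the asked flask. The north-east run, with a cover of 73.5%, ended below it at 57.5% product, while the south-east run, with 33.3%, passed its cover between 1.04 d and 2.08 d and reached 50.8%. Past that crossing, the charged free base cannot hold the whole of the acid, so some of the acid must stand off the base, however much the nucleophile had bound before. Taking the rate of 0.527 d⁻¹ over the first north-east interval to stand for the charge, the south-east reading gives [nucleophile] near 0.00704 M.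

The forecast gives c as 62% and fr as 90%, “with 0.12 M nucleophile left”. We accept its c, and with 2.00% of the electrophile reckoned as quenched substrate, the flask's product passes its cover, so that at least 0.00500 M of acid stands off the base. Taking that floor as protonated nucleophile, with the south-east figure for free nucleophile, our own fr is 58.5%, an estimate on the high side and lower than the forecast's.

The simulation gives c = 62.2% and fr = 32.8%.

    electrophile + nucleophile → acid set free + product (k = 0.210 M⁻¹ h⁻¹)
    nucleophile + acid set free ⇌ protonated nucleophile, settled at all times (K = 12000 M⁻¹)
    acid set free + free base ⇌ salt of the base, settled at all times (K = 35000 M⁻¹)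
    electrophile + protic impurity → quenched substrate (k = 33.0 M⁻¹ h⁻¹)
    2 nucleophile → homo dimer (k = 0.250 M⁻¹ h⁻¹)

At 10.0 d the flask's product stands at 60.2%, which is 10 percentage points past its cover of 50.0%, with 0.00851 M protonated nucleophile against 0.00416 M free nucleophile. The neighbouring flask, charged with 0.013 M electrophile, has a cover of 192%, and its 64.0% product stays below that. There 70.8% of the free base remains, protonated nucleophile is 0.00103 M against 0.00727 M free nucleophile, and fr is 87.6%.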